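## The problem

Target 25 has one ring, a 3,4-dihydro-2H-pyran (O1, C2–C6). Its C5=C6–O1 unit is a β-alkoxyacrylate with the methyl ester on C5. C2 (methyl), C3 (formyl) and C4 (the CH2CO2 arm esterified with hydroxytyrosol) are contiguous stereocentres, 2,3-trans and 3,4-trans, absolute configuration (2S,3R,4R).

The three centres differ in how they can be controlled. C3 is α to the aldehyde and epimerises by enolisation. The C2–O1 bond is β to that aldehyde, and O1 belongs to a vinylogous carboxylate, so it can open and reclose by retro-oxa-Michael/oxa-Michael addition. C4 is neither acidic nor reversible, so it must be set absolutely; it can then steer C2 and C3 under equilibrating conditions.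

The sensitive groups are the enolisable aldehyde, the enol ether and the oxidisable catechol. Two different esters rule out saponification and unselective hydride reagents, and several 1,5-hydroxy-ester relationships along the way invite lactonisation.

The feature that opens the key step is the position of C4. It lies between C5, which becomes a malonate carbon once C6 is written as a carboxyl group, and C3. If C3=C4 is an alkene and C2 carries an ester oxygen, the array is an allylic malonate. A [3,3] shift then forms C4–C5 and leaves a C2=C3 ethylidene, which is the acceptor needed for closing O1–C2.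

## Retrosynthesis

**25 ⇒ 24 (two O–Si bonds).** The catechol is kept as its bis-TBS ether until the last step. Fluoride removal is compatible with the aldehyde and the β-alkoxyacrylate; acid-labile ketals or hydrogenolysable benzyl ethers would not be. All equilibration of the ring is therefore done on 24, before the catechol is free.

**24 ⇒ 23 ⇒ 22 (O1–C2, then the aldehyde oxidation level at the C3 substituent).** Cutting O1–C2 turns the ring into an acyclic enal carrying a formyl-ester enol (23). The alternative cut at C6–O1 would demand a separately made C2 carbinol and an anti C2/C3 relationship. The oxa-Michael cut leaves C4 as the only stereocentre, because C2 and C3 are formed reversibly. The forward reaction must be a 6-endo conjugate addition that can equilibrate. Enal 23 comes from allylic alcohol 22 by an oxidant that touches only allylic carbinols.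

**22 ⇒ 21 ⇒ 20 ⇒ 19 (functional-group level at C6 and at the C3 substituent).** C6 is taken back from the aldehyde to a carboxylic acid by way of thioester 20. A thioester can be reduced to the aldehyde in the presence of the two ordinary esters, which no hydride reagent applied to the triester would achieve. The C3 hydroxymethyl stays as its PMB ether until C6 is an enol. Liberating it earlier would place a free alcohol 1,5 to a thioester.

**19 ⇒ 16 (C4–C5; the key cut).** Acid 19 is the Ireland–Claisen product of allylic methyl malonate 16. The cut removes the only permanent stereocentre and replaces it by a secondary carbinol from the chiral pool and a trisubstituted alkene of defined geometry. Neighbouring cuts (C3–C4 by conjugate addition, C4–arm by enolate chemistry) would require an external source of chirality at C4. The forward step must enolise only the malonate and pass through one chair.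

**16 ⇒ 14 + 15 (ester C–O).** Acylation of secondary allylic alcohol 14 with methyl malonyl chloride 15.

**14 ⇒ 10 + 13 (C3–CH2O).** The oxygenated one-carbon unit is joined to alkenyl iodide 10 by cross-coupling with stannane 13, itself from 11 and 12. It is introduced already as the PMB ether. A free CH2OH cis to the CH2CO2 arm across the alkene would lactonise at once. The coupling precedes acylation, because an alkenylpalladium next to an allylic ester could eliminate to an allene.

**10 ⇒ 8 (C–I and C–H across the alkyne, via 9).** Hydroxyl-directed trans-hydrostannation of alkynoate 8 puts tin on the carbon next to the carbinol and hydrogen anti. This delivers the trisubstituted geometry (iodine cis to the arm) that no carbonyl olefination would give reliably.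

**8 ⇒ 7 + 6 (C(sp)–CH2).** The 3-alkynoate is the coupling product of (S)-but-3-yn-2-ol 7 with diazoacetate 6. The hydroxytyrosyl ester is thus in place from the start and no late transesterification is needed.

**6 ⇒ 3 + 4; 3 ⇒ 2 ⇒ 1.** The diazoacetate comes from alcohol 3 and bromoacetyl bromide 4. Alcohol 3 comes from hydroxytyrosol 1 by exhaustive silylation to 2 and selective release of the primary hydroxyl.

## Roads not taken

**Alternative 1:** amine-catalysed oxa-Michael/Michael annulation. The cut is O1–C2 plus C3–C4. In the forward sense, the enol oxygen of formylglutaconate A2 would add to the iminium ion of crotonaldehyde A1. The resulting enamine carbon would then add in 6-exo fashion to the acrylate terminus, giving A3, which is the same compound as 24.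

- Merits: ring and all three stereocentres arise in one catalytic step from achiral pieces, and the route would be perhaps half as long as the chosen one. In step economy this road is clearly better.
- Weak points: A2 is a vinylogous acid, a poor O-nucleophile and a good leaving group, so the first addition is readily reversed. A2 is also a doubly activated diene ester likely to add to itself. After O-alkylation the acceptor is a donor-substituted dienoate of reduced electrophilicity.
- The decisive weakness is C4. It would be fixed in the irreversible C–C step under remote catalyst control, and it is the one centre that cannot be corrected afterwards.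
- What the chosen plan sets against the shorter count: C4 is derived from a carbinol of known configuration through a predictable chair, and every step has a close relative.

**Alternative 2:** auxiliary-controlled syn aldol across C2–C3. The Z boron enolate of imide A4 would add to acetaldehyde A5 to give adduct A6. The syn relationship of A6 maps onto the 2,3-trans ring arrangement.

- Merits: C2 is set kinetically and very reliably, independent of any equilibrium. In that respect this road is better than the chosen plan, which relies on thermodynamic control at C2.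
- Weak points: the aldol leaves the real problem untouched. A4 already contains C4, flanked by two different acetic acid arms and the β-methoxyacrylate, so an enantioselective synthesis of a desymmetrised glutarate must come first. After the aldol, the imide carbonyl has to be reduced to the C3 aldehyde in the presence of two esters. The ring must then be closed by addition–elimination at C6.
- What the chosen plan sets against the secure C2: no auxiliary, no separate construction of C4, and fewer redox corrections. It accepts that C2 and C3 are left to equilibrate.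

**Alternative 3:** Mukaiyama–Michael union of the side chain with a malonate lactone. The cut is the bond from C4 to the arm methylene. Silyl ketene acetal A8 would add to the alkylidene malonate lactone A7 anti to its C3 substituent, giving lactone A9.

- Merits: the acceptor is highly electrophilic and the facial bias of a 5,6-disubstituted dihydropyranone is dependable. The silylated hydroxytyrosyl unit arrives late, so it is carried through few steps. On convergence this road is better.
- Weak points: A7 needs C2 and C3 set beforehand in an anti relationship by separate stereoselective steps. Its γ-hydrogen invites deconjugation. A9 has C6 at the lactone oxidation level, so a chemoselective reduction of one carbonyl among three esters must follow, then PMB removal and oxidation.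
- What the chosen plan sets against the better convergence: C6 is reached from a free carboxylic acid, which is easy to single out, and the one stereocentre made deliberately is the one that cannot be repaired.

Key step: step 9

Remark on notation: TBS = tert-butyldimethylsilyl, PMB = 4-methoxybenzyl, Q = 2-[3,4-bis(tert-butyldimethylsilyloxy)phenyl]ethyl; ring atoms are numbered O1, C2 (methyl), C3 (formyl), C4 (arm), C5 (ester), C6 throughout, also in open-chain precursors.

Assumption: the 2-formyl esters 21–23 are written as their hydroxymethylidene (enol) tautomers, which equilibrate freely with the aldehyde forms, so neither C5 nor the enol geometry is specified.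

## Route

Step 1
Reactants: 1 hydroxytyrosol
Product: 2 tert-butyl{2-[3,4-bis(tert-butyldimethylsilyloxy)phenyl]ethoxy}dimethylsilane
Conditions: TBSCl (3.5 equiv), imidazole, DMF, rt
Reagents that add atoms: tert-butyldimethylsilyl chloride, CC(C)(C)[Si](C)(C)Cl
Why: Imidazole-promoted silylation of all three hydroxyl groups; exhaustive protection avoids any need for selectivity between phenol and alcohol.

Step 2
Reactants: 2 tris-TBS ether of hydroxytyrosol
Product: 3 2-[3,4-bis(tert-butyldimethylsilyloxy)phenyl]ethanol (Q–OH)
Conditions: camphorsulfonic acid (cat.), MeOH/CH2Cl2, 0 °C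
Reagents that add atoms: none
Why: Acid-catalysed methanolysis cleaves the primary alkyl silyl ether much faster than aryl silyl ethers (selective desilylation), freeing only the hydroxyl to be acylated.

Step 3
Reactants: 3 Q–OH; 4 bromoacetyl bromide
Product: 6 Q diazoacetate, via bromoacetate 5 (not isolated)
Conditions: NaHCO3, MeCN, 0 °C; then TsNHNHTs, DBU, 0 °C
Reagents that add atoms: N,N'-ditosylhydrazine, Cc1ccc(cc1)S(=O)(=O)NNS(=O)(=O)c1ccc(C)cc1 (supplies the two diazo nitrogens)
Why: O-Acylation by the acyl bromide, then the ditosylhydrazine diazoacetate synthesis: N-alkylation by the bromoacetate and twofold base-induced loss of sulfinate. The DBU exposure is short, cold and anhydrous, so the aryl silyl ethers should persist.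

Step 4
Reactants: 7 (S)-but-3-yn-2-ol; 6 Q diazoacetate
Product: 8 Q (S)-5-hydroxyhex-3-ynoate
Conditions: CuI (5 mol%), MeCN, rt
Reagents that add atoms: none
Why: Base-free CuI-catalysed coupling of a terminal alkyne with a diazoacetate (copper acetylide, carbene formation and migratory insertion, protonation) gives the 3-alkynoate without isomerisation to the allenoate. The carbinol centre is not involved, and the neutral medium should not promote O–H insertion.

Step 5
Reactants: 8 Q (S)-5-hydroxyhex-3-ynoate
Product: 10 Q (S,Z)-5-hydroxy-4-iodohex-3-enoate, via alkenylstannane 9 (not isolated)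
Conditions: [Cp*RuCl]4 (cat.), Bu3SnH, CH2Cl2, rt; then I2, 0 °C
Reagents that add atoms: tributyltin hydride, CCCC[SnH](CCCC)CCCC (its Bu3Sn group is held by 9 only); iodine, II
Why: The free propargylic hydroxyl directs the ruthenium-catalysed trans-hydrostannation, placing tin on the alkyne carbon next to the carbinol with hydrogen anti. Iododestannylation then proceeds with retention, giving the Z iodide with iodine cis to the CH2CO2Q group.

Step 6
Reactants: 11 tributyl(iodomethyl)stannane; 12 4-methoxybenzyl alcohol
Product: 13 tributyl[(4-methoxybenzyloxy)methyl]stannane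
Conditions: NaH, THF/DMF, 0 °C → rt
Reagents that add atoms: none
Why: Williamson ether synthesis; the alkoxide displaces iodide from the primary iodomethylstannane by an SN2 reaction.

Step 7
Reactants: 10 Q (S,Z)-5-hydroxy-4-iodohex-3-enoate; 13 tributyl[(4-methoxybenzyloxy)methyl]stannane
Product: 14 Q (S,E)-5-hydroxy-4-[(4-methoxybenzyloxy)methyl]hex-3-enoate
Conditions: Pd(PPh3)4 (cat.), CuI (cat.), DMF, 60 °C
Reagents that add atoms: none
Why: Stille coupling of an alkenyl iodide with an α-alkoxymethylstannane, with CuI assisting transfer of the alkoxymethyl group; alkene geometry is retained and the free secondary hydroxyl is tolerated. Delivering the carbon as its PMB ether avoids a free CH2OH cis to the arm ester, which would lactonise.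

Step 8
Reactants: 14 Q (S,E)-5-hydroxy-4-[(4-methoxybenzyloxy)methyl]hex-3-enoate; 15 methyl malonyl chloride
Product: 16 1-methyl 3-[(2S,3E)-3-[(4-methoxybenzyloxy)methyl]-6-oxo-6-(Q-oxy)hex-3-en-2-yl] propanedioate
Conditions: pyridine, CH2Cl2, 0 °C
Reagents that add atoms: none
Why: Acylation of the secondary allylic alcohol by the acid chloride with pyridine as base; the carbinol configuration and the alkene are untouched.

Step 9
Reactants: 16 (S)-allylic methyl malonate
Product: 19 (3S,4Z)-2-(methoxycarbonyl)-4-[(4-methoxybenzyloxy)methyl]-3-[2-oxo-2-(Q-oxy)ethyl]hex-4-enoic acid, via silyl ketene acetal 17 (not isolated), via trimethylsilyl ester 18 (not isolated)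
Conditions: TMSOTf, Et3N, toluene, 0 → 60 °C; then aqueous citric acid, 0 °C
Reagents that add atoms: trimethylsilyl triflate, C[Si](C)(C)OS(=O)(=O)C(F)(F)F (its Me3Si group is held by 17 and 18 and is lost on work-up)
Why: Soft enolisation (TMSOTf on the malonate carbonyl, Et3N removing the doubly activated proton) gives silyl ketene acetal 17, which undergoes a concerted suprafacial [3,3] shift (Ireland–Claisen rearrangement) to silyl ester 18, and aqueous acid frees acid 19. The closest known reaction type is the ester-enolate Claisen rearrangement of allylic malonates under silylating conditions. No ring closes. The one lasting new stereocentre, C4, is controlled by the (S)-carbinol: in the chair with the C2 methyl equatorial, the C2–O bond breaks and the C4–C5 bond forms on the same face of the allyl unit, so the carbinol configuration and the E geometry of C3=C4 fix C4 as drawn and place the methyl trans to C4 on the new ethylidene. The step needs chair over boat and equatorial over axial methyl, which the acyclic substrate and the 1,3-diaxial clash of an axial methyl secure. It also needs enolisation of the malonate alone, which its acidity, many pK units below that of the β,γ-unsaturated arm ester, secures. C5 forms as a mixture, which is irrelevant because it later becomes sp2.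

Step 10
Reactants: 19 malonic half-acid
Product: 20 S-ethyl thioester of 19 (1-methyl 3-S-ethyl malonate with the C4 substituents unchanged)
Conditions: EtSH, EDC·HCl, DMAP (cat.), CH2Cl2, 0 °C
Reagents that add atoms: ethanethiol, CCS
Why: Carbodiimide/DMAP thioesterification (Steglich type) of the only free carboxyl group; the low temperature guards against decarboxylation of the malonic half-acid.

Step 11
Reactants: 20 S-ethyl thioester
Product: 21 methyl (3R,4Z)-2-(hydroxymethylidene)-4-[(4-methoxybenzyloxy)methyl]-3-[2-oxo-2-(Q-oxy)ethyl]hex-4-enoate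
Conditions: Et3SiH, Pd/C (10%), acetone, rt
Reagents that add atoms: none
Why: Fukuyama reduction takes the thioester selectively to the aldehyde and leaves both esters, the PMB ether and the trisubstituted alkene alone. The product rests as the hydrogen-bonded enol, which stops further reduction.

Step 12
Reactants: 21 formyl-ester enol with PMB ether
Product: 22 methyl (3R,4Z)-4-(hydroxymethyl)-2-(hydroxymethylidene)-3-[2-oxo-2-(Q-oxy)ethyl]hex-4-enoate
Conditions: DDQ, CH2Cl2/pH 7 buffer, 0 °C
Reagents that add atoms: none
Why: Oxidative PMB cleavage (hydride abstraction from the electron-rich benzyl ether, hydrolysis of the oxocarbenium ion). The electron-poor enol and the silylated catechol are much less easily oxidised; the buffer keeps the medium from catalysing lactonisation.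

Step 13
Reactants: 22 allylic alcohol
Product: 24 methyl (2S,3R,4R)-3-formyl-2-methyl-4-[2-oxo-2-(Q-oxy)ethyl]-3,4-dihydro-2H-pyran-5-carboxylate, via open enal 23 (not isolated)
Conditions: MnO2, CH2Cl2, rt; filter; then Et3N (cat.), CH2Cl2, rt
Reagents that add atoms: none
Why: MnO2 oxidises only the allylic carbinol, and the enol oxygen then attacks C2 of enal 23 in a base-catalysed 6-endo-trig oxa-Michael addition; any hemiacetal from 1,2-addition reverts. With Et3N, retro-oxa-Michael opening and aldehyde enolisation stay available, so C2 and C3 are set under thermodynamic control by the fixed C4. This should favour the isomer in which all three substituents are trans and pseudo-equatorial, the relative configuration that prevails when open dialdehydes of this aglycone family close.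

Step 14
Reactants: 24 bis-TBS ether of the target
Product: 25 methyl (2S,3R,4R)-4-{2-[2-(3,4-dihydroxyphenyl)ethoxy]-2-oxoethyl}-3-formyl-2-methyl-3,4-dihydro-2H-pyran-5-carboxylate (target)
Conditions: HF·pyridine, pyridine, THF, 0 °C → rt
Reagents that add atoms: none
Why: Fluoride-mediated cleavage of the two aryl silyl ethers; the buffered reagent is neither basic nor strongly acidic, so the α-formyl centre, the C2–O1 bond and the β-alkoxyacrylate should not be disturbed.

## Compound list

1 | hydroxytyrosol, 2-(3,4-dihydroxyphenyl)ethanol | OCCc1ccc(O)c(O)c1 | starting material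
2 | tert-butyl{2-[3,4-bis(tert-butyldimethylsilyloxy)phenyl]ethoxy}dimethylsilane | CC(C)(C)[Si](C)(C)OCCc1ccc(O[Si](C)(C)C(C)(C)C)c(O[Si](C)(C)C(C)(C)C)c1 | intermediate
3 | 2-[3,4-bis(tert-butyldimethylsilyloxy)phenyl]ethanol (Q–OH) | OCCc1ccc(O[Si](C)(C)C(C)(C)C)c(O[Si](C)(C)C(C)(C)C)c1 | intermediate
4 | bromoacetyl bromide | BrCC(Br)=O | starting material
5 | 2-[3,4-bis(tert-butyldimethylsilyloxy)phenyl]ethyl bromoacetate | BrCC(=O)OCCc1ccc(O[Si](C)(C)C(C)(C)C)c(O[Si](C)(C)C(C)(C)C)c1 | intermediate (not isolated)
6 | 2-[3,4-bis(tert-butyldimethylsilyloxy)phenyl]ethyl diazoacetate | [N-]=[N+]=CC(=O)OCCc1ccc(O[Si](C)(C)C(C)(C)C)c(O[Si](C)(C)C(C)(C)C)c1 | intermediate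
7 | (S)-but-3-yn-2-ol | C[C@H](O)C#C | starting material
8 | 2-[3,4-bis(tert-butyldimethylsilyloxy)phenyl]ethyl (S)-5-hydroxyhex-3-ynoate | C[C@H](O)C#CCC(=O)OCCc1ccc(O[Si](C)(C)C(C)(C)C)c(O[Si](C)(C)C(C)(C)C)c1 | intermediate
9 | 2-[3,4-bis(tert-butyldimethylsilyloxy)phenyl]ethyl (S,Z)-5-hydroxy-4-(tributylstannyl)hex-3-enoate (tin cis to the CH2CO2Q group) | C[C@H](O)/C([Sn](CCCC)(CCCC)CCCC)=C/CC(=O)OCCc1ccc(O[Si](C)(C)C(C)(C)C)c(O[Si](C)(C)C(C)(C)C)c1 | intermediate (not isolated)
10 | 2-[3,4-bis(tert-butyldimethylsilyloxy)phenyl]ethyl (S,Z)-5-hydroxy-4-iodohex-3-enoate | C[C@H](O)/C(I)=C/CC(=O)OCCc1ccc(O[Si](C)(C)C(C)(C)C)c(O[Si](C)(C)C(C)(C)C)c1 | intermediate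
11 | tributyl(iodomethyl)stannane | CCCC[Sn](CCCC)(CCCC)CI | starting material
12 | 4-methoxybenzyl alcohol | COc1ccc(CO)cc1 | starting material
13 | tributyl[(4-methoxybenzyloxy)methyl]stannane | CCCC[Sn](CCCC)(CCCC)COCc1ccc(OC)cc1 | intermediate
14 | 2-[3,4-bis(tert-butyldimethylsilyloxy)phenyl]ethyl (S,E)-5-hydroxy-4-[(4-methoxybenzyloxy)methyl]hex-3-enoate (carbinol carbon trans to the CH2CO2Q group) | C[C@H](O)/C(COCc1ccc(OC)cc1)=C/CC(=O)OCCc2ccc(O[Si](C)(C)C(C)(C)C)c(O[Si](C)(C)C(C)(C)C)c2 | intermediate
15 | methyl malonyl chloride, methyl 3-chloro-3-oxopropanoate | COC(=O)CC(Cl)=O | starting material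
16 | 1-methyl 3-[(2S,3E)-6-{2-[3,4-bis(tert-butyldimethylsilyloxy)phenyl]ethoxy}-3-[(4-methoxybenzyloxy)methyl]-6-oxohex-3-en-2-yl] propanedioate (key-step precursor) | C[C@H](OC(=O)CC(=O)OC)/C(COCc1ccc(OC)cc1)=C/CC(=O)OCCc2ccc(O[Si](C)(C)C(C)(C)C)c(O[Si](C)(C)C(C)(C)C)c2 | intermediate
17 | trimethylsilyl ketene acetal of 16 on the allyl-ester carbonyl | C[C@H](OC(O[Si](C)(C)C)=CC(=O)OC)/C(COCc1ccc(OC)cc1)=C/CC(=O)OCCc2ccc(O[Si](C)(C)C(C)(C)C)c(O[Si](C)(C)C(C)(C)C)c2 | intermediate (not isolated)
18 | trimethylsilyl ester of acid 19 | C[Si](C)(C)OC(=O)C(C(=O)OC)[C@H](CC(=O)OCCc1ccc(O[Si](C)(C)C(C)(C)C)c(O[Si](C)(C)C(C)(C)C)c1)/C(COCc2ccc(OC)cc2)=C/C | intermediate (not isolated)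
19 | (3S,4Z)-3-(2-{2-[3,4-bis(tert-butyldimethylsilyloxy)phenyl]ethoxy}-2-oxoethyl)-2-(methoxycarbonyl)-4-[(4-methoxybenzyloxy)methyl]hex-4-enoic acid, C2 unassigned (key-step product) | OC(=O)C(C(=O)OC)[C@H](CC(=O)OCCc1ccc(O[Si](C)(C)C(C)(C)C)c(O[Si](C)(C)C(C)(C)C)c1)/C(COCc2ccc(OC)cc2)=C/C | intermediate
20 | S-ethyl thioester of 19 | CCSC(=O)C(C(=O)OC)[C@H](CC(=O)OCCc1ccc(O[Si](C)(C)C(C)(C)C)c(O[Si](C)(C)C(C)(C)C)c1)/C(COCc2ccc(OC)cc2)=C/C | intermediate
21 | methyl (3R,4Z)-3-(2-{2-[3,4-bis(tert-butyldimethylsilyloxy)phenyl]ethoxy}-2-oxoethyl)-2-(hydroxymethylidene)-4-[(4-methoxybenzyloxy)methyl]hex-4-enoate | COC(=O)C(=CO)[C@H](CC(=O)OCCc1ccc(O[Si](C)(C)C(C)(C)C)c(O[Si](C)(C)C(C)(C)C)c1)/C(COCc2ccc(OC)cc2)=C/C | intermediate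
22 | methyl (3R,4Z)-3-(2-{2-[3,4-bis(tert-butyldimethylsilyloxy)phenyl]ethoxy}-2-oxoethyl)-4-(hydroxymethyl)-2-(hydroxymethylidene)hex-4-enoate | COC(=O)C(=CO)[C@H](CC(=O)OCCc1ccc(O[Si](C)(C)C(C)(C)C)c(O[Si](C)(C)C(C)(C)C)c1)/C(CO)=C/C | intermediate
23 | methyl (3R,4Z)-3-(2-{2-[3,4-bis(tert-butyldimethylsilyloxy)phenyl]ethoxy}-2-oxoethyl)-4-formyl-2-(hydroxymethylidene)hex-4-enoate | COC(=O)C(=CO)[C@H](CC(=O)OCCc1ccc(O[Si](C)(C)C(C)(C)C)c(O[Si](C)(C)C(C)(C)C)c1)/C(C=O)=C/C | intermediate (not isolated)
24 | methyl (2S,3R,4R)-4-(2-{2-[3,4-bis(tert-butyldimethylsilyloxy)phenyl]ethoxy}-2-oxoethyl)-3-formyl-2-methyl-3,4-dihydro-2H-pyran-5-carboxylate | COC(=O)C1=CO[C@@H](C)[C@H](C=O)[C@H]1CC(=O)OCCc1ccc(O[Si](C)(C)C(C)(C)C)c(O[Si](C)(C)C(C)(C)C)c1 | intermediate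
25 | methyl (2S,3R,4R)-4-{2-[2-(3,4-dihydroxyphenyl)ethoxy]-2-oxoethyl}-3-formyl-2-methyl-3,4-dihydro-2H-pyran-5-carboxylate | COC(=O)C1=CO[C@@H](C)[C@H](C=O)[C@H]1CC(=O)OCCc1ccc(O)c(O)c1 | target

## Step count and risks

Total: 14 steps. Longest linear sequence: 13 steps (steps 1–5 and 7–14, from hydroxytyrosol 1); step 6 is a one-step side branch.

**Step 9 (key step).** The malonate-derived ketene acetal is stabilised, so the rearrangement may stall. Prolonged warming with TMSOTf/Et3N could then ionise the secondary allylic ester, or silylate and conjugate the β,γ-unsaturated arm ester. Leakage through a boat or an axial-methyl chair would erode the configuration at C4.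

Fallback, from 14 back to the route at 21: alcohol 14 is added to methyl propiolate (N-methylmorpholine cat., CH2Cl2) to give the (E)-β-(allyloxy)acrylate F1. Thermal Claisen rearrangement of this allyl vinyl ether (toluene, about 150 °C, sealed vessel) forms the same C4–C5 bond through the same chair, on the same face. It delivers the 2-formyl ester 21 directly, so 16, 19 and 20 are bypassed.

**Step 4.** The free propargylic hydroxyl may undergo copper-carbene O–H insertion in competition with the acetylide pathway. Traces of base could also isomerise the 3-alkynoate to the allenoate.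

Fallback, from 7 back to the route at 8: butynol 7 is silylated (Et3SiCl, imidazole) to the triethylsilyl ether F2. F2 is coupled with 6 under the same CuI conditions to give the silylated alkynoate F3. Mild aqueous acid (AcOH/THF/H2O, rt), which spares aryl silyl ethers, then releases 8.

**Step 7.** Transfer of the sp3 alkoxymethyl group from tin is slow. Butyl transfer, protodeiodination or palladium-induced migration of the β,γ-alkene into conjugation may then take over.

Fallback, from 10 back to the route at 14: stannane 13 undergoes tin–lithium exchange (BuLi, THF, −78 °C) and the lithium reagent is trapped with ZnBr2 to give [(4-methoxybenzyloxy)methyl]zinc bromide F4. Negishi coupling of F4 in excess (one equivalent is consumed by the hydroxyl) with iodide 10 (Pd(PPh3)4, THF, rt) gives 14. Transmetalation from zinc is fast at room temperature.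

**Step 11.** Pd/C with Et3SiH may saturate the ethylidene, cleave the PMB ether reductively, or reduce the product further.

Fallback, from 19 back to the route at 21: the carboxylic acid of 19 is reduced chemoselectively with BH3·SMe2 (THF, −10 °C) to the β-hydroxy ester F5. F5 is oxidised without delay, because its hydroxyl is 1,5 to the arm ester, with Dess–Martin periodinane (NaHCO3, CH2Cl2) to 21.

**Step 13.** The hydroxy aldehyde 22 may rest as a six-membered lactol, which slows the allylic oxidation or diverts it to a lactone. The free alcohol may also lactonise onto either ester. After closure, the C2 epimer may be present in the equilibrium mixture; it would be separated and resubmitted to Et3N.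

Fallback, from 21 back to the route at 24: the enol of 21 is capped (TBSCl, imidazole, CH2Cl2) as silyl enol ether F6, so no aldehyde is present when the alcohol is freed. DDQ gives allylic alcohol F7 and MnO2 gives enal F8. Brief treatment with AcOH/THF/H2O cleaves the vinylogous silyl ester far faster than the aryl silyl ethers, and catalytic Et3N then closes the ring to 24.

## Further compounds

F1 | step 9 | 2-[3,4-bis(tert-butyldimethylsilyloxy)phenyl]ethyl (S,E)-5-{[(E)-3-methoxy-3-oxoprop-1-en-1-yl]oxy}-4-[(4-methoxybenzyloxy)methyl]hex-3-enoate | C[C@H](O/C=C/C(=O)OC)/C(COCc1ccc(OC)cc1)=C/CC(=O)OCCc2ccc(O[Si](C)(C)C(C)(C)C)c(O[Si](C)(C)C(C)(C)C)c2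
F2 | step 4 | (S)-triethyl(but-3-yn-2-yloxy)silane | C[C@H](O[Si](CC)(CC)CC)C#C
F3 | step 4 | 2-[3,4-bis(tert-butyldimethylsilyloxy)phenyl]ethyl (S)-5-(triethylsilyloxy)hex-3-ynoate | C[C@H](O[Si](CC)(CC)CC)C#CCC(=O)OCCc1ccc(O[Si](C)(C)C(C)(C)C)c(O[Si](C)(C)C(C)(C)C)c1
F4 | step 7 | [(4-methoxybenzyloxy)methyl]zinc bromide | COc1ccc(COC[Zn]Br)cc1
F5 | step 11 | methyl (3S,4Z)-3-(2-{2-[3,4-bis(tert-butyldimethylsilyloxy)phenyl]ethoxy}-2-oxoethyl)-2-(hydroxymethyl)-4-[(4-methoxybenzyloxy)methyl]hex-4-enoate, C2 unassigned | COC(=O)C(CO)[C@H](CC(=O)OCCc1ccc(O[Si](C)(C)C(C)(C)C)c(O[Si](C)(C)C(C)(C)C)c1)/C(COCc2ccc(OC)cc2)=C/C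
F6 | step 13 | tert-butyldimethylsilyl enol ether of 21 | COC(=O)C(=CO[Si](C)(C)C(C)(C)C)[C@H](CC(=O)OCCc1ccc(O[Si](C)(C)C(C)(C)C)c(O[Si](C)(C)C(C)(C)C)c1)/C(COCc2ccc(OC)cc2)=C/C
F7 | step 13 | tert-butyldimethylsilyl enol ether of 22 | COC(=O)C(=CO[Si](C)(C)C(C)(C)C)[C@H](CC(=O)OCCc1ccc(O[Si](C)(C)C(C)(C)C)c(O[Si](C)(C)C(C)(C)C)c1)/C(CO)=C/C
F8 | step 13 | tert-butyldimethylsilyl enol ether of 23 | COC(=O)C(=CO[Si](C)(C)C(C)(C)C)[C@H](CC(=O)OCCc1ccc(O[Si](C)(C)C(C)(C)C)c(O[Si](C)(C)C(C)(C)C)c1)/C(C=O)=C/C
A1 | alternative 1 | (E)-crotonaldehyde | C/C=C/C=O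
A2 | alternative 1 | 1-methyl 5-{2-[3,4-bis(tert-butyldimethylsilyloxy)phenyl]ethyl} (E)-2-(hydroxymethylidene)pent-3-enedioate (enol of the 2-formylglutaconate) | COC(=O)C(=CO)/C=C/C(=O)OCCc1ccc(O[Si](C)(C)C(C)(C)C)c(O[Si](C)(C)C(C)(C)C)c1
A3 | alternative 1 | bis-silyl ether of the target (same compound as 24) | COC(=O)C1=CO[C@@H](C)[C@H](C=O)[C@H]1CC(=O)OCCc3ccc(O[Si](C)(C)C(C)(C)C)c(O[Si](C)(C)C(C)(C)C)c3
A4 | alternative 2 | N-acyl benzyloxazolidinone carrying C4, the arm ester and the β-methoxyacrylate | COC(=O)/C(=C/OC)[C@H](CC(=O)OCCc3ccc(O[Si](C)(C)C(C)(C)C)c(O[Si](C)(C)C(C)(C)C)c3)CC(=O)N1[C@H](Cc2ccccc2)COC1=O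
A5 | alternative 2 | acetaldehyde | CC=O
A6 | alternative 2 | syn aldol adduct with C2, C3 and C4 in place | COC(=O)/C(=C/OC)[C@H](CC(=O)OCCc3ccc(O[Si](C)(C)C(C)(C)C)c(O[Si](C)(C)C(C)(C)C)c3)[C@H]([C@H](C)O)C(=O)N1[C@H](Cc2ccccc2)COC1=O
A7 | alternative 3 | methyl (5S,6S)-5-[(4-methoxybenzyloxy)methyl]-6-methyl-2-oxo-5,6-dihydro-2H-pyran-3-carboxylate (substituents trans) | O=C1O[C@@H](C)[C@H](COCc2ccc(OC)cc2)C=C1C(=O)OC
A8 | alternative 3 | trimethylsilyl ketene acetal of 2-[3,4-bis(tert-butyldimethylsilyloxy)phenyl]ethyl acetate | C=C(O[Si](C)(C)C)OCCc1ccc(O[Si](C)(C)C(C)(C)C)c(O[Si](C)(C)C(C)(C)C)c1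
A9 | alternative 3 | 3-methoxycarbonyl δ-lactone carrying the complete side chain at C4 (C5 undefined) | COC(=O)C1C(=O)O[C@@H](C)[C@H](COCc2ccc(OC)cc2)[C@H]1CC(=O)OCCc3ccc(O[Si](C)(C)C(C)(C)C)c(O[Si](C)(C)C(C)(C)C)c3
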